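Amounts first: 0.40 mM of catalyst faces 20 mM of substrate, so each catalyst must turn 50.0 times, and I can count the catalyst by how long it lingers in each form.

substrate 20 mM; partner 60.0 mM; free catalyst 0.40 mM

    substrate + free catalyst → catalyst intermediate A (k1 = 3900 L mol⁻¹ min⁻¹)
    catalyst intermediate A ⇌ catalyst intermediate B (K2 = 1.9, k2 = 26 min⁻¹)
    partner + catalyst intermediate B ⇌ catalyst intermediate C (K3 = 7.9 L mol⁻¹, k3 = 2400 L mol⁻¹ min⁻¹)
    catalyst intermediate C → catalyst intermediate D (k4 = 580 min⁻¹)
    catalyst intermediate D → released group + catalyst intermediate E (k5 = 28 min⁻¹)
    catalyst intermediate E → free catalyst + target (k6 = 12 min⁻¹)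
    substrate + catalyst intermediate A ⇌ idle complex, settled at all times (K7 = 4800 L mol⁻¹)

1. the form that holds most of the catalyst when 20% of the substrate are converted (idle complex / catalyst intermediate D / catalyst intermediate B / free catalyst / catalyst intermediate A / catalyst intermediate E)
2. its share of the catalyst then

At 20% converted, with bound substrate counted as converted, free substrate S is 16.0 mM, and partner P is at least 56.0 mM. I assume steady turnover and call a form's stay its amount divided by the turnover rate. Free catalyst, C, D and E together stay 0.137 min. With P at its floor, B stays 0.0113 min and A stays 0.0444 min. The balance of step 7 gives 76.8 idle complexes per A, so the idle stay is that many times the stay of A.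

Set against A by itself, the idle share stays under 98.7%. Adding the other stays at full length, with A at its shortest, 0.0385 min, gives a floor of 94.1%. Keeping A's longest stay and dropping B lowers the ceiling to 95.0%. All stays summed make the lap, the catalyst charged divided by the rate of making target: 3.60 min. I commit to idle complex at 94.7%.

The forecast names idle complex at 94.7%, which stands between my floor of 94.1% and my ceiling of 95.0%; its ground: “Treat the catalyst forms as being in quasi-steady state”.

The simulation gives idle complex at 94.7%, after 31.8 min.

At 20.0 min the round is turning while idle complex, an off-cycle form and so no resting state of the round, holds 95.1% of the catalyst and target stands at 9.79%. By 200 min substrate stands at 0% and free catalyst at 100%. The simulated rate of making target at 20% converted, 0.111 mM min⁻¹, makes the lap 3.60 min. In the flask with twice the partner, the reckoned lap at 20% converted shrinks by the factor 0.932, and the simulated factor on the time to that conversion is 0.936.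

The numbers of this flask were chosen freely; what happens was integrated by code.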